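The runs were computed with made-up constants, noise included.

Does the ochre flask keep the ratio of isomer of the product to target that it starts with, or does isomer overtake target by 4.0 d?

the same everywhere: substrate 0.17 M; impurity 0.28 mM

| charge | free catalyst | remark | time |
|---|---|---|---|
| ochre | 0.26 mM | the very flask that is asked about, followed so far |  |
| blue | 0.39 mM | run made earlier |  |
| flask | 0.26 mM |  | 4.0 d |

- ochre (time / h: isomer of the product / %, target / %): 6.00: 0.5, 27.0; 12.0: 1.2, 27.4; 15.0: 1.5, 25.7; 25.0: 0, 28.0; 30.0: 0.6, 25.5
- blue (time / d: isomer of the product / %, target / %): 0.625: 8.9, 29.6; 1.04: 14.9, 27.3; 1.67: 22.4, 25.5; 2.50: 29.2, 21.1; 3.00: 36.0, 21.3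

(readings scatter by 1 percentage point)

- ratio of isomer of the product to target at 4.0 min
- ratio of isomer of the product to target at 4.0 d
- which of isomer of the product and target there is more of at 4.0 d

- what was read earlier has a scatter of 1 percentage point, one standard deviation
- what may be going on: substrate + free catalyst <-> target + free catalyst; substrate + free catalyst <-> isomer of the product + free catalyst; free catalyst + impurity -> spent catalyst

Step 1. Free catalyst charged minus impurity charged, as a fraction of the free catalyst charged, is −7.69% in the ochre flask and 28.2% in the blue run. This is the catalyst margin: the share of free catalyst that outlives the impurity, if each impurity takes one catalyst. Below zero, as in the ochre flask, more impurity is charged than free catalyst.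

Step 2. The readings fit the signs. Ochre target stays between 25.5% and 28.0% from 6.00 h to 30.0 h, while blue isomer climbs to 36.0% at 3.00 d. So the ochre flask is expected to stall with 7.14% of its impurity left.

Step 3. A stalled mixture keeps its composition. Ochre target averages 26.7%, and the last isomer reading, 0.6%, gives a ratio of 0.0225 at 4.0 d.

Step 4. The early ratio counts forward passage, not net target. Blue's first reading gives target over substrate of 0.481, so target alone approaches 32.5%. A logarithmic relaxation to that limit puts the forward passage into target in the ochre flask at 46.6% of the charge. The ratio at 4.0 min, if target is still far from its limit then, is 0.0129.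

Step 5. The weak link is that one isomer reading, which lies within the scatter of 1 percentage point. All five ochre readings average 0.760%, give or take 0.45 points, so this mean is poorly determined. The committed ratios become 0.0163 at 4.0 min and 0.0285 at 4.0 d, with target ahead. Isomer is the reading to watch.

The forecast gives 0.017 at 4.0 min, slightly above this early ratio, and 0.028 at 4.0 d, with target ahead: “The ochre mixture should stay frozen until 4 d”.

The ochre flask gives 0.0183 and 0.0320, with target ahead, at 26.6% against 0.851%.

    substrate + free catalyst ⇌ target + free catalyst, rate k1*[substrate]*[free catalyst] forward; the back reaction follows from the equilibrium constant (K = 0.450, k = 1.30 /M/s)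
    substrate + free catalyst ⇌ isomer of the product + free catalyst, rate k2*[substrate]*[free catalyst] forward; the back reaction follows from the equilibrium constant (K = 8.20, k = 0.0220 /M/s)
    free catalyst + impurity → spent catalyst (k = 5.60 /M/s)

The margin of −7.69% foretold 7.14% of the impurity left in the ochre flask; 7.14% stands there at 4.00 d, with free catalyst at 0%, and the hour of reading makes no difference to the ratio at that time. A neighbouring flask with impurity at 7.0 × 10⁻⁵ M, other charges as in the ochre flask, has a margin of 73.1%. At 4.00 d its free catalyst stands at 73.1% and its impurity at 0%. There isomer holds 58.7%, more than target at 12.9%, a ratio of 4.57.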